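The α-methylene-γ-lactone (O1, C2, C3, C3a, C11a; cyclodeca[b]furan numbering) is treated as the Baeyer–Villiger image of a 2-methylidenecyclobutanone. That four-membered ring is assembled in one operation by [2+2] cycloaddition of a vinylketene (C2=C11a, from Wolff rearrangement of a dienyl diazoketone) across the oxygen-bearing double bond of an alkoxyallene locked in a dioxolane. This forms C2–C3 and C3a–C11a and the quaternary carbinol carbon C3a; the epimerisable C11a then equilibrates. Oxygen insertion into C2–C11a gives the lactone, a Nozaki–Hiyama–Kishi closure at C5–C6 completes the ten-membered ring, and the two esters are installed last.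

Key step: step 13

Remark: locants such as C2, C3, C3a, C4, C5, C6 and C11a in the Why lines are those of the target named as a cyclodeca[b]furan-2-one; geranyl acetate, (R)-solketal, angelic acid, propargyl alcohol and 2-methoxypropene are taken as commercial.

Step 1
Reactants: 1 geranyl acetate
Product: 2 (2E)-5-(3,3-dimethyloxiran-2-yl)-3-methylpent-2-en-1-yl acetate (racemic at the oxirane)
Conditions: mCPBA, NaHCO3, CH2Cl2, 0 °C
Reagents that add atoms: 3-chloroperbenzoic acid, OOC(=O)c1cccc(Cl)c1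
Why: Prilezhaev epoxidation is fastest at the remote, electron-rich trisubstituted olefin, the 2,3-olefin being deactivated by the allylic acetate; the new stereocentre is erased in step 2.

Step 2
Reactants: 2 (2E)-5-(3,3-dimethyloxiran-2-yl)-3-methylpent-2-en-1-yl acetate
Product: 3 (2E)-3-methyl-6-oxohex-2-en-1-yl acetate
Conditions: H5IO6, THF/Et2O, 0 °C
Reagents that add atoms: none
Why: Periodic acid opens the epoxide to the glycol and cleaves it in the same pot (Malaprade cleavage), leaving the (E)-allylic acetate untouched.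

Step 3
Reactants: 3 (2E)-3-methyl-6-oxohex-2-en-1-yl acetate
Product: 4 (2E,6Z)-7-iodo-3-methylocta-2,6-dien-1-yl acetate
Conditions: EtPPh3I, nBuLi, THF; I2, −78 °C; NaHMDS, −20 °C; then 3, −78 °C
Reagents that add atoms: ethyltriphenylphosphonium iodide, CC[P+](c1ccccc1)(c1ccccc1)c1ccccc1.[I-]; iodine, II
Why: Stork–Zhao olefination with the α-iodoethyl ylide should give the (Z)-2-iodo-2-alkene under the kinetic control usual for non-stabilised ylides, which fixes the geometry of the future C6=C7 olefin.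

Step 4
Reactants: 4 (2E,6Z)-7-iodo-3-methylocta-2,6-dien-1-yl acetate
Product: 5 (2E,6Z)-7-iodo-3-methylocta-2,6-dien-1-ol
Conditions: K2CO3 (cat.), MeOH, 0 °C to rt
Reagents that add atoms: none
Why: Base-catalysed transesterification removes the acetate without touching the vinyl iodide.

Step 5
Reactants: 5 (2E,6Z)-7-iodo-3-methylocta-2,6-dien-1-ol
Product: 6 (2E,6Z)-7-iodo-3-methylocta-2,6-dienal
Conditions: MnO2, CH2Cl2, rt
Reagents that add atoms: none
Why: MnO2 oxidises the allylic alcohol selectively to the enal without E/Z isomerisation.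

Step 6
Reactants: 6 (2E,6Z)-7-iodo-3-methylocta-2,6-dienal
Product: 7 (2E,6Z)-7-iodo-3-methylocta-2,6-dienoic acid
Conditions: NaClO2, NaH2PO4, 2-methyl-2-butene, tBuOH/H2O, 0 °C
Reagents that add atoms: sodium chlorite, [Na+].[O-]Cl=O
Why: Pinnick oxidation converts the enal into the acid without attacking the olefins, the hypochlorite being scavenged by 2-methyl-2-butene.

Step 7
Reactants: 7 (2E,6Z)-7-iodo-3-methylocta-2,6-dienoic acid
Product: 9 (3E,7Z)-1-diazo-8-iodo-4-methylnona-3,7-dien-2-one, via acid chloride 8 (not isolated)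
Conditions: (COCl)2, DMF (cat.), CH2Cl2, 0 °C; evaporate; CH2N2 (3 equiv), Et2O, 0 °C
Reagents that add atoms: diazomethane, C=[N+]=[N-]
Why: Acylation of excess diazomethane by the acid chloride (first stage of an Arndt–Eistert sequence) gives the α-diazo enone without added base, because a second equivalent of diazomethane consumes the HCl.

Step 8
Reactants: 10 prop-2-yn-1-ol; 11 2-methoxypropene
Product: 12 3-[(2-methoxypropan-2-yl)oxy]prop-1-yne
Conditions: PPTS (cat.), CH2Cl2, 0 °C
Reagents that add atoms: none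
Why: Acid-catalysed addition of the alcohol to the enol ether gives the mixed acetone ketal that later supplies the isopropylidene bridge.

Step 9
Reactants: 12 3-[(2-methoxypropan-2-yl)oxy]prop-1-yne
Product: 13 1-[(2-methoxypropan-2-yl)oxy]propa-1,2-diene
Conditions: KOtBu (0.2 equiv), THF, 40 °C
Reagents that add atoms: none
Why: Base-catalysed propargyl-to-allenyl isomerisation of a propargylic ether stops at the conjugated alkoxyallene.

Step 10
Reactants: 14 (R)-(2,2-dimethyl-1,3-dioxolan-4-yl)methanol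
Product: 15 (S)-2,2-dimethyl-1,3-dioxolane-4-carbaldehyde
Conditions: (COCl)2, DMSO, CH2Cl2, −78 °C; Et3N; used at once
Reagents that add atoms: none
Why: Swern oxidation gives the configurationally labile α-alkoxy aldehyde without epimerisation (the descriptor changes from R to S only through the change in substituent priorities).

Step 11
Reactants: 13 1-[(2-methoxypropan-2-yl)oxy]propa-1,2-diene; 15 (S)-2,2-dimethyl-1,3-dioxolane-4-carbaldehyde
Product: 17 (1S)-1-[(4S)-2,2-dimethyl-1,3-dioxolan-4-yl]-2-[(2-methoxypropan-2-yl)oxy]buta-2,3-dien-1-ol, via lithioallene 16 (not isolated)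
Conditions: 13, nBuLi, THF, −40 °C; then 15, −78 °C; NaHCO3 work-up
Reagents that add atoms: none
Why: The allene is lithiated at its oxygen-bearing carbon and should add to the aldehyde in the Felkin–Anh sense (ring oxygen anti to the nucleophile, no chelation of lithium in THF), giving the anti adduct and thereby the configuration of the future C4.

Step 12
Reactants: 17 (1S)-1-[(4S)-2,2-dimethyl-1,3-dioxolan-4-yl]-2-[(2-methoxypropan-2-yl)oxy]buta-2,3-dien-1-ol
Product: 18 (4S,4'S)-5-ethenylidene-2,2,2',2'-tetramethyl-4,4'-bi(1,3-dioxolane)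
Conditions: PPTS (0.05 equiv), 4 Å MS, CH2Cl2, 0 °C; Et3N quench
Reagents that add atoms: none
Why: Intramolecular transketalisation: the very labile methoxyisopropyl ketal should ionise faster than the allene is protonated, and the neighbouring hydroxyl closes the dioxolane (5-exo), tying the allene oxygen to the C4 oxygen.

Step 13
Reactants: 9 (3E,7Z)-1-diazo-8-iodo-4-methylnona-3,7-dien-2-one; 18 (4S,4'S)-5-ethenylidene-2,2,2',2'-tetramethyl-4,4'-bi(1,3-dioxolane)
Product: 21 (1S,4R,8S)-8-[(4S)-2,2-dimethyl-1,3-dioxolan-4-yl]-1-[(1E,5Z)-6-iodo-2-methylhepta-1,5-dien-1-yl]-6,6-dimethyl-3-methylidene-5,7-dioxaspiro[3.4]octan-2-one, via vinylketene 19 (not isolated), via C1-epimeric cyclobutanone 20 (not isolated)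
Conditions: hν (450 nm LEDs), 18 (1.5 equiv), CH2Cl2, rt, slow conversion; then Et3N (2 equiv), rt
Reagents that add atoms: none
Why: Irradiation expels N2 from 9 and Wolff rearrangement with alkenyl migration gives vinylketene 19, whose electrophilic carbonyl carbon attacks the nucleophilic central carbon of the allenyl ether while the ketene α-carbon closes onto the oxygen-bearing carbon, a thermal ketene–allene [2+2] cycloaddition (closest known type: ketene plus allene or enol ether giving 2-alkylidenecyclobutanones). The four-membered ring is closed by this two-bond cycloaddition, suprafacial on the allene, and ends up spiro to the dioxolane; no other ring forms. The spiro carbon (future C3a) is set by approach of the ketene to the face of the exocyclic double bond anti to the dioxolanyl substituent on the neighbouring ring carbon, which the five-membered lock holds in place. The carbon carrying the dienyl chain (future C11a) is expected to form first as epimer 20 (larger ketene substituent syn to the more crowded neighbour) and is then equilibrated by Et3N through the enol to the more stable 21, with the chain trans to the ring carbon and cis to the ring oxygen. Regioselectivity (carbonyl carbon to central allene carbon) is secured by the enol-ether polarisation of the allene, and chemoselectivity over ketene dimerisation by slow photochemical release of the ketene into an excess of 18.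

Step 14
Reactants: 21 the spiro cyclobutanone of step 13
Product: 22 (4S,5S,6S)-4-[(4S)-2,2-dimethyl-1,3-dioxolan-4-yl]-6-[(1E,5Z)-6-iodo-2-methylhepta-1,5-dien-1-yl]-2,2-dimethyl-9-methylidene-1,3,7-trioxaspiro[4.4]nonan-8-one
Conditions: 30% aq H2O2, Na2HPO4, (CF3)2CHOH, 0 °C to rt
Reagents that add atoms: hydrogen peroxide, OO
Why: Baeyer–Villiger oxidation of the strained ketone by H2O2 activated through hydrogen bonding leaves the olefins and the vinyl iodide alone; the secondary allylic carbon should migrate in preference to the sp2 carbon and does so with retention, carrying the C11a configuration into the lactone.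

Step 15
Reactants: 22 the bis-acetonide lactone of step 14
Product: 23 (4S,5S,6S)-4-[(1S)-1,2-dihydroxyethyl]-6-[(1E,5Z)-6-iodo-2-methylhepta-1,5-dien-1-yl]-2,2-dimethyl-9-methylidene-1,3,7-trioxaspiro[4.4]nonan-8-one
Conditions: AcOH/H2O (7:3), rt
Reagents that add atoms: none
Why: The terminal isopropylidene acetal should hydrolyse much faster than the hindered, inductively deactivated spiro acetal next to the lactone (selective acetal hydrolysis).

Step 16
Reactants: 23 the diol of step 15
Product: 24 (4R,5S,6S)-6-[(1E,5Z)-6-iodo-2-methylhepta-1,5-dien-1-yl]-2,2-dimethyl-9-methylidene-8-oxo-1,3,7-trioxaspiro[4.4]nonane-4-carbaldehyde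
Conditions: NaIO4, THF/pH 7 buffer, 0 °C
Reagents that add atoms: none
Why: Malaprade glycol cleavage releases the aldehyde carbon (future C5) under neutral conditions that do not epimerise the adjacent alkoxy centre, and the temporary stereocentre is erased.

Step 17
Reactants: 24 the aldehyde of step 16
Product: 25 (3aS,4S,5S,6Z,10E,11aS)-5-hydroxy-3a,4-(isopropylidenedioxy)-6,10-dimethyl-3-methylidene-3a,4,5,8,9,11a-hexahydrocyclodeca[b]furan-2(3H)-one
Conditions: CrCl2 (15 equiv), NiCl2 (cat.), degassed DMSO/THF, rt, 2 mM, syringe-pump addition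
Reagents that add atoms: none
Why: Nozaki–Hiyama–Kishi reaction: the (Z)-alkenylchromium formed with retention of geometry adds to the aldehyde and closes the ten-membered ring (10-exo-trig) at C5–C6, and Felkin–Anh attack anti to the C4–O bond of the dioxolane is expected to give the 5S carbinol.

Step 18
Reactants: 26 angelic acid [(2Z)-2-methylbut-2-enoic acid]
Product: 27 (2Z)-2-methylbut-2-en-1-ol
Conditions: LiAlH4, Et2O, 0 °C
Reagents that add atoms: none
Why: 1,2-Hydride reduction of the acid gives the allylic alcohol without isomerising the (Z)-olefin.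

Step 19
Reactants: 27 (2Z)-2-methylbut-2-en-1-ol
Product: 28 [(2R,3S)-2,3-dimethyloxiran-2-yl]methanol
Conditions: Ti(OiPr)4 (cat.), D-(−)-diethyl tartrate (cat.), tBuOOH, 4 Å MS, CH2Cl2, −20 °C
Reagents that add atoms: tert-butyl hydroperoxide, CC(C)(C)OO
Why: Sharpless asymmetric epoxidation: the D-tartrate ligand delivers oxygen to the face that gives the (2R,3S)-epoxy alcohol (reagent control), and the (Z)-olefin fixes the relative configuration.

Step 20
Reactants: 28 [(2R,3S)-2,3-dimethyloxiran-2-yl]methanol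
Product: 29 (2S,3S)-2,3-dimethyloxirane-2-carboxylic acid
Conditions: RuCl3 (cat.), NaIO4, MeCN/CCl4/H2O, rt
Reagents that add atoms: water, O
Why: RuO4 generated in situ oxidises the primary alcohol to the acid without opening the epoxide (the C2 descriptor changes from R to S only through the change in priorities).

Step 21
Reactants: 25 the macrocyclic allylic alcohol of step 17; 29 (2S,3S)-2,3-dimethyloxirane-2-carboxylic acid
Product: 31 (3aS,4S,5S,6Z,10E,11aS)-3a,4-(isopropylidenedioxy)-6,10-dimethyl-3-methylidene-2-oxo-2,3,3a,4,5,8,9,11a-octahydrocyclodeca[b]furan-5-yl (2S,3S)-2,3-dimethyloxirane-2-carboxylate, via mixed anhydride 30 (not isolated)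
Conditions: 29, 2,4,6-trichlorobenzoyl chloride, Et3N, THF, rt; then 25, DMAP, toluene, rt
Reagents that add atoms: none
Why: Yamaguchi esterification acylates the only free hydroxyl (C5) with retention, the acetal keeping the C3a and C4 oxygens masked.

Step 22
Reactants: 31 the acetonide ester of step 21
Product: 32 (3aR,4S,5S,6Z,10E,11aS)-3a,4-dihydroxy-6,10-dimethyl-3-methylidene-2-oxo-2,3,3a,4,5,8,9,11a-octahydrocyclodeca[b]furan-5-yl (2S,3S)-2,3-dimethyloxirane-2-carboxylate
Conditions: PPTS (0.3 equiv), ethylene glycol (10 equiv), MeCN, 40 °C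
Reagents that add atoms: none
Why: Acid-catalysed transketalisation to ethylene glycol removes the isopropylidene bridge under conditions that the deactivated glycidic-ester epoxide and the 1,5-diene should tolerate.

Step 23
Reactants: 32 the diol of step 22
Product: 33 (3aS,4S,5S,6Z,10E,11aS)-4-acetoxy-3a-hydroxy-6,10-dimethyl-3-methylidene-2-oxo-2,3,3a,4,5,8,9,11a-octahydrocyclodeca[b]furan-5-yl (2S,3S)-2,3-dimethyloxirane-2-carboxylate (CNP0271187.2)
Conditions: Ac2O, pyridine, DMAP (cat.), CH2Cl2, 0 °C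
Reagents that add atoms: acetic anhydride, CC(=O)OC(C)=O
Why: DMAP-catalysed acetylation takes place at the secondary C4 hydroxyl only, the tertiary C3a hydroxyl being too hindered.

Compound list
1 | geranyl acetate | CC(=O)OC/C=C(\C)CCC=C(C)C | starting material
2 | (2E)-5-(3,3-dimethyloxiran-2-yl)-3-methylpent-2-en-1-yl acetate | CC(=O)OC/C=C(\C)CCC1OC1(C)C | intermediate
3 | (2E)-3-methyl-6-oxohex-2-en-1-yl acetate | CC(=O)OC/C=C(\C)CCC=O | intermediate
4 | (2E,6Z)-7-iodo-3-methylocta-2,6-dien-1-yl acetate | CC(=O)OC/C=C(\C)CC/C=C(/C)I | intermediate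
5 | (2E,6Z)-7-iodo-3-methylocta-2,6-dien-1-ol | OC/C=C(\C)CC/C=C(/C)I | intermediate
6 | (2E,6Z)-7-iodo-3-methylocta-2,6-dienal | O=C/C=C(\C)CC/C=C(/C)I | intermediate
7 | (2E,6Z)-7-iodo-3-methylocta-2,6-dienoic acid | OC(=O)/C=C(\C)CC/C=C(/C)I | intermediate
8 | (2E,6Z)-7-iodo-3-methylocta-2,6-dienoyl chloride | ClC(=O)/C=C(\C)CC/C=C(/C)I | intermediate
9 | (3E,7Z)-1-diazo-8-iodo-4-methylnona-3,7-dien-2-one | [N-]=[N+]=CC(=O)/C=C(\C)CC/C=C(/C)I | intermediate
10 | prop-2-yn-1-ol | C#CCO | starting material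
11 | 2-methoxypropene | COC(C)=C | starting material
12 | 3-[(2-methoxypropan-2-yl)oxy]prop-1-yne | C#CCOC(C)(C)OC | intermediate
13 | 1-[(2-methoxypropan-2-yl)oxy]propa-1,2-diene | C=C=COC(C)(C)OC | intermediate
14 | (R)-(2,2-dimethyl-1,3-dioxolan-4-yl)methanol | OC[C@@H]1COC(C)(C)O1 | starting material
15 | (S)-2,2-dimethyl-1,3-dioxolane-4-carbaldehyde | O=C[C@@H]1COC(C)(C)O1 | intermediate
16 | 1-lithio-1-[(2-methoxypropan-2-yl)oxy]propa-1,2-diene | [Li]C(=C=C)OC(C)(C)OC | intermediate
17 | (1S)-1-[(4S)-2,2-dimethyl-1,3-dioxolan-4-yl]-2-[(2-methoxypropan-2-yl)oxy]buta-2,3-dien-1-ol | C=C=C(OC(C)(C)OC)[C@@H](O)[C@@H]1COC(C)(C)O1 | intermediate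
18 | (4S,4'S)-5-ethenylidene-2,2,2',2'-tetramethyl-4,4'-bi(1,3-dioxolane) | C=C=C1OC(C)(C)O[C@H]1[C@@H]2COC(C)(C)O2 | intermediate
19 | (3E,7Z)-8-iodo-4-methylnona-1,3,7-trien-1-one | O=C=C/C=C(\C)CC/C=C(/C)I | intermediate
20 | (1R,4R,8S)-8-[(4S)-2,2-dimethyl-1,3-dioxolan-4-yl]-1-[(1E,5Z)-6-iodo-2-methylhepta-1,5-dien-1-yl]-6,6-dimethyl-3-methylidene-5,7-dioxaspiro[3.4]octan-2-one | C=C1C(=O)[C@H](/C=C(\C)CC/C=C(/C)I)[C@@]12OC(C)(C)O[C@H]2[C@@H]3COC(C)(C)O3 | intermediate
21 | (1S,4R,8S)-8-[(4S)-2,2-dimethyl-1,3-dioxolan-4-yl]-1-[(1E,5Z)-6-iodo-2-methylhepta-1,5-dien-1-yl]-6,6-dimethyl-3-methylidene-5,7-dioxaspiro[3.4]octan-2-one | C=C1C(=O)[C@@H](/C=C(\C)CC/C=C(/C)I)[C@@]12OC(C)(C)O[C@H]2[C@@H]3COC(C)(C)O3 | intermediate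
22 | (4S,5S,6S)-4-[(4S)-2,2-dimethyl-1,3-dioxolan-4-yl]-6-[(1E,5Z)-6-iodo-2-methylhepta-1,5-dien-1-yl]-2,2-dimethyl-9-methylidene-1,3,7-trioxaspiro[4.4]nonan-8-one | C=C1C(=O)O[C@@H](/C=C(\C)CC/C=C(/C)I)[C@@]12OC(C)(C)O[C@H]2[C@@H]3COC(C)(C)O3 | intermediate
23 | (4S,5S,6S)-4-[(1S)-1,2-dihydroxyethyl]-6-[(1E,5Z)-6-iodo-2-methylhepta-1,5-dien-1-yl]-2,2-dimethyl-9-methylidene-1,3,7-trioxaspiro[4.4]nonan-8-one | C=C1C(=O)O[C@@H](/C=C(\C)CC/C=C(/C)I)[C@@]12OC(C)(C)O[C@H]2[C@@H](O)CO | intermediate
24 | (4R,5S,6S)-6-[(1E,5Z)-6-iodo-2-methylhepta-1,5-dien-1-yl]-2,2-dimethyl-9-methylidene-8-oxo-1,3,7-trioxaspiro[4.4]nonane-4-carbaldehyde | C=C1C(=O)O[C@@H](/C=C(\C)CC/C=C(/C)I)[C@@]12OC(C)(C)O[C@H]2C=O | intermediate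
25 | (3aS,4S,5S,6Z,10E,11aS)-5-hydroxy-3a,4-(isopropylidenedioxy)-6,10-dimethyl-3-methylidene-3a,4,5,8,9,11a-hexahydrocyclodeca[b]furan-2(3H)-one | C=C1C(=O)O[C@H]2/C=C(\C)CC/C=C(/C)[C@H](O)[C@@H]3OC(C)(C)O[C@@]123 | intermediate
26 | angelic acid, (2Z)-2-methylbut-2-enoic acid | C/C=C(/C)C(=O)O | starting material
27 | (2Z)-2-methylbut-2-en-1-ol | C/C=C(/C)CO | intermediate
28 | [(2R,3S)-2,3-dimethyloxiran-2-yl]methanol | OC[C@@]1(C)O[C@H]1C | intermediate
29 | (2S,3S)-2,3-dimethyloxirane-2-carboxylic acid | OC(=O)[C@@]1(C)O[C@H]1C | intermediate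
30 | (2S,3S)-2,3-dimethyloxirane-2-carboxylic 2,4,6-trichlorobenzoic anhydride | O=C(OC(=O)c1c(Cl)cc(Cl)cc1Cl)[C@@]2(C)O[C@H]2C | intermediate
31 | (3aS,4S,5S,6Z,10E,11aS)-3a,4-(isopropylidenedioxy)-6,10-dimethyl-3-methylidene-2-oxo-2,3,3a,4,5,8,9,11a-octahydrocyclodeca[b]furan-5-yl (2S,3S)-2,3-dimethyloxirane-2-carboxylate | C=C1C(=O)O[C@H]2/C=C(\C)CC/C=C(/C)[C@H](OC(=O)[C@@]4(C)O[C@H]4C)[C@@H]3OC(C)(C)O[C@@]123 | intermediate
32 | (3aR,4S,5S,6Z,10E,11aS)-3a,4-dihydroxy-6,10-dimethyl-3-methylidene-2-oxo-2,3,3a,4,5,8,9,11a-octahydrocyclodeca[b]furan-5-yl (2S,3S)-2,3-dimethyloxirane-2-carboxylate | C=C1C(=O)O[C@H]2/C=C(\C)CC/C=C(/C)[C@H](OC(=O)[C@@]3(C)O[C@H]3C)[C@H](O)[C@]12O | intermediate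
33 | (3aS,4S,5S,6Z,10E,11aS)-4-acetoxy-3a-hydroxy-6,10-dimethyl-3-methylidene-2-oxo-2,3,3a,4,5,8,9,11a-octahydrocyclodeca[b]furan-5-yl (2S,3S)-2,3-dimethyloxirane-2-carboxylate | C=C1C(=O)O[C@H]2/C=C(\C)CC/C=C(/C)[C@H](OC(=O)[C@@]3(C)O[C@H]3C)[C@H](OC(C)=O)[C@]12O | target

Total step count: 23. Longest linear sequence: 15 steps (steps 1–7, 13–17, 21–23).

Steps most likely to fail

Step 13. The transient vinylketene may dimerise, or acylate the allene without ring closure, faster than it is trapped, and the two new centres may form with low selectivity. The fallback sets out from 9 and 18 and comes back at 21. Irradiation of 9 (450 nm) in the presence of dimethylamine traps the ketene as (3E,7Z)-8-iodo-N,N,4-trimethylnona-3,7-dienamide F1. Tf2O and 2,4,6-collidine in ClCH2CH2Cl convert F1 into the far more electrophilic keteniminium salt N-[(3E,7Z)-8-iodo-4-methylnona-1,3,7-trien-1-ylidene]-N-methylmethanaminium triflate F2. F2 should undergo the stepwise cationic keteniminium [2+2] cycloaddition with 18, with the same regiochemistry and the same facial bias, to the spiro cyclobutaniminium triflate F3. Aqueous NaHCO3 hydrolysis and Et3N equilibration then give 21.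

Step 17. The alkenylchromium may add to the aldehyde with poor facial selectivity within the forming ring, so that the C5 epimer is formed alongside or instead of 25. The fallback sets out from 24 and comes back at 31. The epimer, (3aS,4S,5R,6Z,10E,11aS)-5-hydroxy-3a,4-(isopropylidenedioxy)-6,10-dimethyl-3-methylidene-3a,4,5,8,9,11a-hexahydrocyclodeca[b]furan-2(3H)-one F4, is separated and esterified with acid 29 under Mitsunobu conditions (PPh3, DIAD, toluene, 0 °C). This inverts C5 and gives 31, so both epimers converge on the same ester.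

Step 14. The sp2 carbon may migrate instead of the allylic carbon, or the peroxide may attack the exocyclic enone. The fallback sets out from 21 and comes back at 22. Photochemical ring expansion (λ > 300 nm, Pyrex, THF/H2O) cleaves the ketone on its allylic side, and the oxacarbene, formed with retention, is captured by water to give the lactol (4S,5S,6S)-4-[(4S)-2,2-dimethyl-1,3-dioxolan-4-yl]-8-hydroxy-6-[(1E,5Z)-6-iodo-2-methylhepta-1,5-dien-1-yl]-2,2-dimethyl-9-methylidene-1,3,7-trioxaspiro[4.4]nonane F5 (anomer mixture). MnO2 in CH2Cl2 oxidises this allylic lactol to lactone 22.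

Further compounds
F1 | step 13 | (3E,7Z)-8-iodo-N,N,4-trimethylnona-3,7-dienamide | CN(C)C(=O)C/C=C(\C)CC/C=C(/C)I
F2 | step 13 | N-[(3E,7Z)-8-iodo-4-methylnona-1,3,7-trien-1-ylidene]-N-methylmethanaminium trifluoromethanesulfonate | C[N+](C)=C=C/C=C(\C)CC/C=C(/C)I.[O-]S(=O)(=O)C(F)(F)F
F3 | step 13 | N-[(1R,4R,8S)-8-[(4S)-2,2-dimethyl-1,3-dioxolan-4-yl]-1-[(1E,5Z)-6-iodo-2-methylhepta-1,5-dien-1-yl]-6,6-dimethyl-3-methylidene-5,7-dioxaspiro[3.4]octan-2-ylidene]-N-methylmethanaminium trifluoromethanesulfonate | C=C1C(=[N+](C)C)[C@@H](/C=C(\C)CC/C=C(/C)I)[C@@]12OC(C)(C)O[C@H]2[C@@H]3COC(C)(C)O3.[O-]S(=O)(=O)C(F)(F)F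
F4 | step 17 | (3aS,4S,5R,6Z,10E,11aS)-5-hydroxy-3a,4-(isopropylidenedioxy)-6,10-dimethyl-3-methylidene-3a,4,5,8,9,11a-hexahydrocyclodeca[b]furan-2(3H)-one | C=C1C(=O)O[C@H]2/C=C(\C)CC/C=C(/C)[C@@H](O)[C@@H]3OC(C)(C)O[C@@]123
F5 | step 14 | (4S,5S,6S)-4-[(4S)-2,2-dimethyl-1,3-dioxolan-4-yl]-8-hydroxy-6-[(1E,5Z)-6-iodo-2-methylhepta-1,5-dien-1-yl]-2,2-dimethyl-9-methylidene-1,3,7-trioxaspiro[4.4]nonane | C=C1C(O)O[C@@H](/C=C(\C)CC/C=C(/C)I)[C@@]12OC(C)(C)O[C@H]2[C@@H]3COC(C)(C)O3
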